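## Retrosynthetic overview

1. The side chain is numbered C1' (on the quinone ring) to C36'. The quinone ring is unmasked last from a 1,4-dimethoxynaphthalene. No ring is formed in the route, because both rings of the naphthalene core are bought intact.
2. The key disconnection is C7'–C8'. Two plain 1-alkenes are joined by one-pot hydroalumination, Zr-catalysed asymmetric carboalumination (ZACA) and protonolysis. One is a C36 hexaene (C8'–C36', vinyl = C8'=C9'); the other is a dimethoxynaphthyl diene (core + C1'–C7', vinyl = C7' plus the future 7'-methyl carbon). This single operation makes the bond, the (7'R) centre and the methyl branch.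
3. Enabling feature: C7' is a CH(CH3) bonded to the unbranched CH2 C8', which is the exact retron of n-alkyl–Al addition across a vinyl group. The six other C=C bonds (at C2', C14', C18', C22', C26', C34') are all trisubstituted and so are inert to both the aluminium hydride and the zirconocene.
4. The C36 hexaene comes from allyl sulfone alkylation/desulfonylation at C16'–C17' and a Cu-catalysed Grignard–allylic bromide coupling at C28'–C29'. Farnesol supplies C17'–C28'. The (R)-citronellyl chiral pool supplies both C11' (citronellal) and C31' (citronellyl bromide).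
5. The naphthyl diene comes from methylalumination of hept-1-en-6-yne, which sets the 2'E alkene, followed by Ni-catalysed coupling with the chloromethylnaphthalene to make C1'–C2'.

Key step: step 16

Assumption: the facial sense of (−)-bis(1-neomenthylindenyl)zirconium dichloride, (−)-(NMI)2ZrCl2, in n-alkylalumination is taken to be the one known for methylalumination of 1-alkenes (the face that leads to (R)-2-methylalkan-1-ols after oxidation), which maps onto (7'R) here; the (+)-antipode would serve if the sense were reversed.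

## Route

Step 1
Reactants: 1 5-bromopent-1-ene
Product: 2 hept-1-en-6-yne
Conditions: LiC≡CH·H2NCH2CH2NH2 (1.2 equiv), DMSO, 0 °C to rt
Reagents that add atoms: lithium acetylide ethylenediamine complex, [Li]C#C.NCCN
Why: SN2 alkylation of lithium acetylide by an unhindered primary bromide in DMSO is a standard terminal-alkyne synthesis and leaves the vinyl group untouched.

Step 2
Reactants: 3 1,4-dimethoxy-2-methylnaphthalene
Product: 4 2-(chloromethyl)-1,4-dimethoxy-3-methylnaphthalene
Conditions: (CH2O)n, conc. aq HCl, AcOH, rt to 40 °C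
Reagents that add atoms: paraformaldehyde (as formaldehyde), C=O; hydrogen chloride, Cl
Why: Blanc-type chloromethylation is an electrophilic aromatic substitution that can only take the single free position of the electron-rich dimethoxy-substituted ring, ortho to a methoxy group.

Step 3
Reactants: 2 hept-1-en-6-yne; 4 2-(chloromethyl)-1,4-dimethoxy-3-methylnaphthalene
Product: 6 1,4-dimethoxy-2-methyl-3-[(2E)-3-methylocta-2,7-dien-1-yl]naphthalene, via alkenyldimethylalane 5 (not isolated)
Conditions: Me3Al (2 equiv), Cp2ZrCl2 (20 mol %), ClCH2CH2Cl, 0 °C to rt; volatiles removed; then 4, NiCl2(PPh3)2 (3 mol %)/n-BuLi (6 mol %) (gives zerovalent nickel), THF, rt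
Reagents that add atoms: trimethylaluminium, C[Al](C)C
Why: Zr-catalysed syn-methylalumination of the terminal alkyne, which is much faster than any reaction of the vinyl group, fixes the 2'E geometry in 5, and the zerovalent-nickel-catalysed cross-coupling of alkenylalanes with benzylic chlorides forms C1'–C2' with retention of that geometry.

Step 4
Reactants: 7 (2E,6E)-farnesol
Product: 8 tert-butyl(diphenyl)silyl ether of (2E,6E)-farnesol
Conditions: TBDPSCl, imidazole, DMF, 0 °C to rt
Reagents that add atoms: tert-butyl(chloro)diphenylsilane, CC(C)(C)[Si](Cl)(c1ccccc1)c1ccccc1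
Why: Standard silylation of a primary allylic alcohol gives an ether that withstands the oxidation, bromination and Grignard chemistry that follow.

Step 5
Reactants: 8 farnesyl TBDPS ether
Product: 9 (2E,6E,10E)-12-{[tert-butyl(diphenyl)silyl]oxy}-2,6,10-trimethyldodeca-2,6,10-trien-1-ol
Conditions: SeO2 (10 mol %), t-BuOOH (3 equiv), salicylic acid (10 mol %), CH2Cl2, 0 °C to rt
Reagents that add atoms: tert-butyl hydroperoxide (oxygen relayed by SeO2), CC(C)(C)OO
Why: Riley-type SeO2 allylic oxidation (ene reaction, then [2,3]-sigmatropic shift) prefers the most electron-rich and least hindered terminal isopropylidene group and oxidises only its E-methyl group, while the C2=C3 alkene is deactivated by the allylic silyloxy group.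

Step 6
Reactants: 9 ω-hydroxyfarnesyl TBDPS ether
Product: 10 tert-butyl{[(2E,6E,10E)-12-bromo-3,7,11-trimethyldodeca-2,6,10-trien-1-yl]oxy}diphenylsilane
Conditions: PBr3 (0.4 equiv), Et2O, −10 °C
Reagents that add atoms: phosphorus tribromide, BrP(Br)Br
Why: Bromination of a primary allylic alcohol with PBr3 at low temperature goes by SN2 displacement of the phosphite ester without allylic shift or loss of E geometry, and the robust silyl ether survives.

Step 7
Reactants: 11 (R)-citronellyl bromide [(6R)-8-bromo-2,6-dimethyloct-2-ene]; 10 ω-bromofarnesyl TBDPS ether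
Product: 13 tert-butyl{[(2E,6E,10E,15S)-3,7,11,15,19-pentamethylicosa-2,6,10,18-tetraen-1-yl]oxy}diphenylsilane, via citronellylmagnesium bromide 12 (not isolated)
Conditions: 11, Mg, THF, rt to 40 °C; then 10, Li2CuCl4 (5 mol %), THF, −40 °C to 0 °C
Reagents that add atoms: none
Why: Copper-catalysed Grignard–allylic bromide cross-coupling (Kochi-type, Li2CuCl4) attacks the unhindered primary carbon C28' rather than the γ-carbon C26', so the E-alkene stays in place, and the C31' stereocentre of the chiral-pool bromide is remote from the reacting carbon.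

Step 8
Reactants: 13 C25 TBDPS ether
Product: 14 (2E,6E,10E,15S)-3,7,11,15,19-pentamethylicosa-2,6,10,18-tetraen-1-ol
Conditions: Bu4NF, THF, rt
Reagents that add atoms: none
Why: Fluoride-induced desilylation is selective for the Si–O bond and touches none of the four alkenes.

Step 9
Reactants: 14 C25 allylic alcohol
Product: 15 (2E,6E,10E,15S)-1-bromo-3,7,11,15,19-pentamethylicosa-2,6,10,18-tetraene
Conditions: PBr3 (0.4 equiv), Et2O, −10 °C; used crude
Reagents that add atoms: phosphorus tribromide, BrP(Br)Br
Why: This is the standard farnesol-to-farnesyl bromide conversion (SN2 on the phosphite ester), which keeps the position and E geometry of the allylic double bond.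

Step 10
Reactants: 15 C25 allylic bromide
Product: 16 {[(2E,6E,10E,15S)-3,7,11,15,19-pentamethylicosa-2,6,10,18-tetraen-1-yl]sulfonyl}benzene
Conditions: PhSO2Na, DMF, rt
Reagents that add atoms: sodium benzenesulfinate, [Na+].[O-]S(=O)c1ccccc1
Why: SN2 S-alkylation of the ambident sulfinate by the primary allylic bromide in DMF gives the sulfone with the C18'=C19' alkene unchanged.

Step 11
Reactants: 17 (R)-citronellal [(3R)-3,7-dimethyloct-6-enal]
Product: 18 (4R)-4,8-dimethylnona-1,7-diene
Conditions: Ph3PCH3Br, KOt-Bu, THF, 0 °C to rt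
Reagents that add atoms: methyltriphenylphosphonium bromide, C[P+](c1ccccc1)(c1ccccc1)c1ccccc1.[Br-]
Why: Wittig methylenation with the non-stabilised ylide installs the vinyl group (C8'=C9'), and the stereocentre (future C11') is β to the carbonyl and cannot epimerise.

Step 12
Reactants: 18 (4R)-4,8-dimethylnona-1,7-diene
Product: 19 (2E,6R)-2,6-dimethylnona-2,8-dien-1-ol
Conditions: SeO2 (10 mol %), t-BuOOH (2 equiv), salicylic acid (10 mol %), CH2Cl2, 0 °C
Reagents that add atoms: tert-butyl hydroperoxide (oxygen relayed by SeO2), CC(C)(C)OO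
Why: Riley-type SeO2 allylic oxidation engages the nucleophilic trisubstituted alkene far faster than the vinyl group and hydroxylates only the E-methyl group, which becomes C16'.

Step 13
Reactants: 19 (2E,6R)-2,6-dimethylnona-2,8-dien-1-ol
Product: 20 (2E,6R)-1-bromo-2,6-dimethylnona-2,8-diene
Conditions: PBr3 (0.4 equiv), Et2O, −10 °C
Reagents that add atoms: phosphorus tribromide, BrP(Br)Br
Why: Low-temperature PBr3 bromination of the primary allylic alcohol proceeds by SN2 without allylic transposition and leaves the vinyl group and the stereocentre alone.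

Step 14
Reactants: 16 C25 allylic sulfone; 20 allylic bromide
Product: 22 {[(4R,7E,11E,15E,19E,24S)-4,8,12,16,20,24,28-heptamethylnonacosa-1,7,11,15,19,27-hexaen-10-yl]sulfonyl}benzene (both epimers at the sulfone carbon C17'), via lithiated sulfone 21 (not isolated)
Conditions: 16, n-BuLi (1.05 equiv), THF/DMPU, −78 °C; then 20, −78 °C to −20 °C
Reagents that add atoms: none
Why: In this Biellmann-type coupling the α-sulfonyl allyl anion 21 is alkylated at its α-carbon by the primary allylic bromide in an SN2 reaction that forms C16'–C17', and the new sulfone-bearing centre needs no control because it is erased in step 15.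

Step 15
Reactants: 22 C36 sulfone
Product: 23 (4R,7E,11E,15E,19E,24S)-4,8,12,16,20,24,28-heptamethylnonacosa-1,7,11,15,19,27-hexaene
Conditions: PdCl2(dppp) (5 mol %), LiEt3BH (2.5 equiv), THF, 0 °C
Reagents that add atoms: none
Why: Palladium-catalysed reductive desulfonylation runs through a π-allyl complex of divalent palladium to which hydride from LiEt3BH is delivered at the less substituted terminus C17', so that with the dppp ligand the C18'=C19' bond should keep its place and E geometry while the isolated alkenes are inert.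

Step 16
Reactants: 23 C36 hexaene; 6 dimethoxynaphthyl diene
Product: 26 1,4-dimethoxy-2-methyl-3-[(2E,7R,11S,14E,18E,22E,26E,31S)-3,7,11,15,19,23,27,31,35-nonamethylhexatriaconta-2,14,18,22,26,34-hexaen-1-yl]naphthalene, via primary diisobutylalane 24 (not isolated), via branched diisobutylalane 25 (not isolated)
Conditions: 23 (1.2 equiv), iBu2AlH (1.2 equiv), hexane, 60 °C; solvent changed to CH2Cl2; 6 (1.0 equiv), (−)-(NMI)2ZrCl2 (5–10 mol %), isobutylaluminoxane (iBuAlO)n (30 mol %), rt; then 2 M aq HCl, 0 °C
Reagents that add atoms: none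
Why: iBu2AlH adds thermally only to the monosubstituted C8'=C9' bond of 23 and places aluminium on C8' (24); the n-alkyl group then passes to the cationic zirconocene formed from (−)-(NMI)2ZrCl2 and isobutylaluminoxane, the vinyl group of 6 inserts into the Zr–C8' bond with C8' bonding to the internal carbon C7' and zirconium to the terminal CH2, Zr/Al exchange releases 25, and acid turns its CH2–Al bond into the 7'-methyl group. The closest known reaction type is the one-pot hydroalumination/Zr-catalysed asymmetric carboalumination of alkenes (ZACA), in which n-alkyl(diisobutyl)alanes made from one 1-alkene add to a second 1-alkene and protonolysis leaves a methyl-branched chain. No ring is closed. The one new stereocentre, C7', is under catalyst control: the C2-symmetric bis(neomenthylindenyl) pocket lets the vinyl group of 6 bind through one face, and the (−)-catalyst should deliver C8' to the face that gives (7'R), independently of the remote C11' and C31' centres. The step needs chemoselectivity for two vinyl groups beside six trisubstituted C=C bonds and two aryl methyl ethers, secured because neither iBu2AlH at this temperature nor the bulky zirconocene accepts trisubstituted alkenes; cross- rather than homo-coupling, secured by consuming the vinyl group of 23 before 6 is added; and transfer of the n-alkyl rather than an isobutyl group with a single insertion, secured because β-branched alkyls (isobutyl and the product alkyl of 25) migrate far more slowly. CH2Cl2 as solvent suppresses the competing cyclic carbozirconation and β-hydride transfer pathways.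

Step 17
Reactants: 26 hydroquinone dimethyl ether
Product: 27 2-methyl-3-[(2E,7R,11S,14E,18E,22E,26E,31S)-3,7,11,15,19,23,27,31,35-nonamethylhexatriaconta-2,14,18,22,26,34-hexaen-1-yl]naphthalene-1,4-dione (CNP0210279.1)
Conditions: (NH4)2Ce(NO3)6 (2.5 equiv), MeCN/CH2Cl2/H2O, 0 °C
Reagents that add atoms: water, O
Why: Oxidative demethylation of a hydroquinone dimethyl ether with (NH4)2Ce(NO3)6 proceeds by two one-electron oxidations with ipso attack of water and loss of methanol, is much faster than oxidation of isolated trisubstituted alkenes, and touches no stereocentre.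

## Compound list

1 | 5-bromopent-1-ene | C=CCCCBr | starting material
2 | hept-1-en-6-yne | C=CCCCC#C | intermediate
3 | 1,4-dimethoxy-2-methylnaphthalene | COc1cc(C)c(OC)c2ccccc12 | starting material
4 | 2-(chloromethyl)-1,4-dimethoxy-3-methylnaphthalene | COc1c(C)c(CCl)c(OC)c2ccccc12 | intermediate
5 | dimethyl[(1E)-2-methylhepta-1,6-dien-1-yl]alumane | C=CCCC/C(C)=C/[Al](C)C | intermediate
6 | 1,4-dimethoxy-2-methyl-3-[(2E)-3-methylocta-2,7-dien-1-yl]naphthalene | C=CCCC/C(C)=C/Cc1c(C)c(OC)c2ccccc2c1OC | intermediate
7 | (2E,6E)-farnesol | CC(C)=CCC/C(C)=C/CC/C(C)=C/CO | starting material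
8 | (2E,6E)-farnesyl tert-butyl(diphenyl)silyl ether | CC(C)=CCC/C(C)=C/CC/C(C)=C/CO[Si](c1ccccc1)(c1ccccc1)C(C)(C)C | intermediate
9 | (2E,6E,10E)-12-{[tert-butyl(diphenyl)silyl]oxy}-2,6,10-trimethyldodeca-2,6,10-trien-1-ol | OC/C(C)=C/CC/C(C)=C/CC/C(C)=C/CO[Si](c1ccccc1)(c1ccccc1)C(C)(C)C | intermediate
10 | tert-butyl{[(2E,6E,10E)-12-bromo-3,7,11-trimethyldodeca-2,6,10-trien-1-yl]oxy}diphenylsilane | BrC/C(C)=C/CC/C(C)=C/CC/C(C)=C/CO[Si](c1ccccc1)(c1ccccc1)C(C)(C)C | intermediate
11 | (R)-citronellyl bromide | CC(C)=CCC[C@@H](C)CCBr | starting material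
12 | [(3R)-3,7-dimethyloct-6-en-1-yl]magnesium bromide | CC(C)=CCC[C@@H](C)CC[Mg]Br | intermediate
13 | tert-butyl{[(2E,6E,10E,15S)-3,7,11,15,19-pentamethylicosa-2,6,10,18-tetraen-1-yl]oxy}diphenylsilane | CC(C)=CCC[C@@H](C)CCC/C(C)=C/CC/C(C)=C/CC/C(C)=C/CO[Si](c1ccccc1)(c1ccccc1)C(C)(C)C | intermediate
14 | (2E,6E,10E,15S)-3,7,11,15,19-pentamethylicosa-2,6,10,18-tetraen-1-ol | CC(C)=CCC[C@@H](C)CCC/C(C)=C/CC/C(C)=C/CC/C(C)=C/CO | intermediate
15 | (2E,6E,10E,15S)-1-bromo-3,7,11,15,19-pentamethylicosa-2,6,10,18-tetraene | CC(C)=CCC[C@@H](C)CCC/C(C)=C/CC/C(C)=C/CC/C(C)=C/CBr | intermediate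
16 | {[(2E,6E,10E,15S)-3,7,11,15,19-pentamethylicosa-2,6,10,18-tetraen-1-yl]sulfonyl}benzene | CC(C)=CCC[C@@H](C)CCC/C(C)=C/CC/C(C)=C/CC/C(C)=C/CS(=O)(=O)c1ccccc1 | intermediate
17 | (R)-citronellal | CC(C)=CCC[C@@H](C)CC=O | starting material
18 | (4R)-4,8-dimethylnona-1,7-diene | CC(C)=CCC[C@@H](C)CC=C | intermediate
19 | (2E,6R)-2,6-dimethylnona-2,8-dien-1-ol | OC/C(C)=C/CC[C@@H](C)CC=C | intermediate
20 | (2E,6R)-1-bromo-2,6-dimethylnona-2,8-diene | BrC/C(C)=C/CC[C@@H](C)CC=C | intermediate
21 | α-lithio derivative of sulfone 16 (Li on C17') | CC(C)=CCC[C@@H](C)CCC/C(C)=C/CC/C(C)=C/CC/C(C)=C/C([Li])S(=O)(=O)c1ccccc1 | intermediate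
22 | hexaene 23 bearing PhSO2 at C17' (C10 of the nonacosahexaene), both epimers at that carbon | CC(C)=CCC[C@@H](C)CCC/C(C)=C/CC/C(C)=C/CC/C(C)=C/C(C/C(C)=C/CC[C@@H](C)CC=C)S(=O)(=O)c1ccccc1 | intermediate
23 | (4R,7E,11E,15E,19E,24S)-4,8,12,16,20,24,28-heptamethylnonacosa-1,7,11,15,19,27-hexaene | CC(C)=CCC[C@@H](C)CCC/C(C)=C/CC/C(C)=C/CC/C(C)=C/CC/C(C)=C/CC[C@@H](C)CC=C | intermediate
24 | primary alane: 23 with H added at C9' and Al(i-Bu)2 at C8' | CC(C)=CCC[C@@H](C)CCC/C(C)=C/CC/C(C)=C/CC/C(C)=C/CC/C(C)=C/CC[C@@H](C)CCC[Al](CC(C)C)CC(C)C | intermediate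
25 | branched alane: 26 with Al(i-Bu)2 on the 7'-methyl carbon | CC(C)=CCC[C@@H](C)CCC/C(C)=C/CC/C(C)=C/CC/C(C)=C/CC/C(C)=C/CC[C@@H](C)CCC[C@@H](C[Al](CC(C)C)CC(C)C)CCC/C(C)=C/Cc1c(C)c(OC)c2ccccc2c1OC | intermediate
26 | 1,4-dimethoxy-2-methyl-3-[(2E,7R,11S,14E,18E,22E,26E,31S)-3,7,11,15,19,23,27,31,35-nonamethylhexatriaconta-2,14,18,22,26,34-hexaen-1-yl]naphthalene | CC(C)=CCC[C@@H](C)CCC/C(C)=C/CC/C(C)=C/CC/C(C)=C/CC/C(C)=C/CC[C@@H](C)CCC[C@@H](C)CCC/C(C)=C/Cc1c(C)c(OC)c2ccccc2c1OC | intermediate
27 | 2-methyl-3-[(2E,7R,11S,14E,18E,22E,26E,31S)-3,7,11,15,19,23,27,31,35-nonamethylhexatriaconta-2,14,18,22,26,34-hexaen-1-yl]naphthalene-1,4-dione | CC(C)=CCC[C@@H](C)CCC/C(C)=C/CC/C(C)=C/CC/C(C)=C/CC/C(C)=C/CC[C@@H](C)CCC[C@@H](C)CCC/C(C)=C/CC1=C(C)C(=O)c2ccccc2C1=O | target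

## Step count and risks

Total step count: 17.
Longest linear sequence: 11 steps (steps 4–10 and 14–17, from farnesol 7).

**Step 16.**
- What may go wrong: discrimination between the two faces of the vinyl group of 6 may be incomplete, and the resulting C7' epimer could hardly be removed. β-Hydride transfer from the isobutyl groups may merely hydroaluminate 6. Transfer of the long alkyl chain to zirconium may be slow.
- Fallback: the same bond is formed stereospecifically instead of under catalyst control. It sets out from 6 and 24 and comes back at 26.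
- Wacker–Tsuji oxidation of the vinyl group of 6 (PdCl2, CuCl, O2, DMF/H2O) would give methyl ketone F1.
- An (R)-selective alcohol dehydrogenase (Lactobacillus brevis enzyme, NADP+, i-PrOH/buffer) would reduce it to the (2R)-alcohol F2, and TsCl/pyridine would give the secondary tosylate F3.
- Iodinolysis of alane 24 (excess I2, THF, 0 °C) would give the primary iodide F4, which magnesium in THF turns into the Grignard reagent F5.
- CuI/TMEDA/LiOMe-catalysed SN2 coupling of F5 with F3 (THF, 0 °C) proceeds with inversion at C7' and would give 26.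

**Step 5.**
- What may go wrong: competing oxidation at the allylic positions of the internal C6=C7 alkene, and over-oxidation of the new alcohol to the enal.
- Fallback: oxidative truncation and rebuilding of the terminus. It sets out from 8 and comes back at 9.
- NBS in THF/H2O at 0 °C adds selectively to the terminal double bond to give bromohydrin F6, and K2CO3/MeOH closes the terminal epoxide F7.
- H5IO6 in THF/Et2O cleaves it to the trisnor aldehyde F8.
- The stabilised ylide Ph3P=C(CH3)CO2Et gives the (E)-enoate F9 by an E-selective Wittig reaction, and iBu2AlH (CH2Cl2, −78 °C) reduces the ester to 9.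

**Step 15.**
- What may go wrong: hydride delivery to the wrong terminus of the π-allyl palladium intermediate (double-bond shift), erosion of E geometry, or palladium hydride isomerisation of the terminal vinyl group that step 16 depends on.
- Fallback: direct allyl–allyl coupling, so that no sulfone is ever introduced. It sets out from 14, uses 20, and comes back at 23.
- Corey–Kim chlorination of 14 (NCS, Me2S, CH2Cl2, −20 °C) gives the allylic chloride F10.
- Activated barium metal (from BaI2 and lithium biphenylide, THF, −78 °C) converts it into the allylbarium chloride F11.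
- F11 couples α,α'-selectively and with retention of alkene geometry with allylic bromide 20 at −78 °C to give 23.

## Further compounds

F1 | step 16 | (6E)-8-(1,4-dimethoxy-3-methylnaphthalen-2-yl)-6-methyloct-6-en-2-one | CC(=O)CCC/C(C)=C/Cc1c(C)c(OC)c2ccccc2c1OC
F2 | step 16 | (2R,6E)-8-(1,4-dimethoxy-3-methylnaphthalen-2-yl)-6-methyloct-6-en-2-ol | C[C@@H](O)CCC/C(C)=C/Cc1c(C)c(OC)c2ccccc2c1OC
F3 | step 16 | (2R,6E)-8-(1,4-dimethoxy-3-methylnaphthalen-2-yl)-6-methyloct-6-en-2-yl 4-methylbenzenesulfonate | C[C@@H](OS(=O)(=O)c1ccc(C)cc1)CCC/C(C)=C/Cc1c(C)c(OC)c2ccccc2c1OC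
F4 | step 16 | primary iodide: 23 with H at C9' and I at C8' | CC(C)=CCC[C@@H](C)CCC/C(C)=C/CC/C(C)=C/CC/C(C)=C/CC/C(C)=C/CC[C@@H](C)CCCI
F5 | step 16 | alkylmagnesium iodide from F4 | CC(C)=CCC[C@@H](C)CCC/C(C)=C/CC/C(C)=C/CC/C(C)=C/CC/C(C)=C/CC[C@@H](C)CCC[Mg]I
F6 | step 5 | terminal bromohydrin of 8 (racemic at the C–Br carbon) | CC(C)(O)C(Br)CC/C(C)=C/CC/C(C)=C/CO[Si](c1ccccc1)(c1ccccc1)C(C)(C)C
F7 | step 5 | 10,11-epoxide of 8 (racemic) | CC1(C)OC1CC/C(C)=C/CC/C(C)=C/CO[Si](c1ccccc1)(c1ccccc1)C(C)(C)C
F8 | step 5 | (4E,8E)-10-{[tert-butyl(diphenyl)silyl]oxy}-4,8-dimethyldeca-4,8-dienal | O=CCC/C(C)=C/CC/C(C)=C/CO[Si](c1ccccc1)(c1ccccc1)C(C)(C)C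
F9 | step 5 | ethyl (2E,6E,10E)-12-{[tert-butyl(diphenyl)silyl]oxy}-2,6,10-trimethyldodeca-2,6,10-trienoate | CCOC(=O)/C(C)=C/CC/C(C)=C/CC/C(C)=C/CO[Si](c1ccccc1)(c1ccccc1)C(C)(C)C
F10 | step 15 | (2E,6E,10E,15S)-1-chloro-3,7,11,15,19-pentamethylicosa-2,6,10,18-tetraene | CC(C)=CCC[C@@H](C)CCC/C(C)=C/CC/C(C)=C/CC/C(C)=C/CCl
F11 | step 15 | allylbarium chloride from F10 | CC(C)=CCC[C@@H](C)CCC/C(C)=C/CC/C(C)=C/CC/C(C)=C/C[Ba]Cl
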